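## Retrosynthetic overview

1. Feature: two resorcinol rings are joined by an unbranched, unfunctionalised chain C1–C14. Its four central methylenes C6–C9 are the ring carbons C2–C5 of a 2,5-disubstituted thiophene once sulfur is removed, and C1–C5 and C10–C14 are two identical 5-arylpentyl arms.
2. Last operations: cleavage of the four ArO–CH3 bonds (BBr3), preceded by reductive excision of sulfur (Raney Ni), which turns the thiophene ring into C6–C9.
3. Key disconnection: C5–C6 and C9–C10, made in one flask by twofold nickel-catalysed coupling of 5-(3,5-dimethoxyphenyl)pentylmagnesium bromide with 2,5-dibromothiophene.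
4. Arm: the aryl–C1 bond comes from 3,5-dimethoxyphenylmagnesium bromide and excess 1,5-dibromopentane under copper catalysis.
5. Rings: none is formed. Both benzene rings and the thiophene ring are bought, and the thiophene ring is opened in step 5.

Key step: step 4

Remark: the target is achiral, so no stereocontrol is needed; the Grignard reagents are drawn as monomeric RMgBr and count as steps of their own because each is made as a titrated stock solution and transferred into a second flask.

## Route

Step 1
Reactants: 1 1-bromo-3,5-dimethoxybenzene
Product: 2 3,5-dimethoxyphenylmagnesium bromide (titrated THF solution)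
Conditions: Mg turnings (1.3 equiv, mechanically activated), THF, 40 °C to reflux, 2 h
Reagents that add atoms: magnesium, [Mg]
Why: Grignard formation by insertion of magnesium into the aryl C–Br bond, in which the two meta methoxy groups are inert and THF keeps the aryl Grignard reagent dissolved.

Step 2
Reactants: 2 3,5-dimethoxyphenylmagnesium bromide; 3 1,5-dibromopentane
Product: 4 1-(5-bromopentyl)-3,5-dimethoxybenzene
Conditions: 3 (4 equiv), Li2CuCl4 (5 mol %), THF, 0 °C; 2 added slowly; then rt, 12 h; aq NH4Cl; excess 3 distilled off in vacuo
Reagents that add atoms: none
Why: Kochi-type copper-catalysed Grignard–alkyl halide coupling, in which the arylcuprate formed from 2 and Li2CuCl4 displaces one primary bromide in SN2 fashion, while the excess of 3 and the inverse slow addition keep the remaining C–Br bond of 4 from reacting.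

Step 3
Reactants: 4 1-(5-bromopentyl)-3,5-dimethoxybenzene
Product: 5 5-(3,5-dimethoxyphenyl)pentylmagnesium bromide (titrated Et2O solution)
Conditions: Mg turnings (1.5 equiv, mechanically activated), Et2O, slow addition of dilute 4, gentle reflux, 2 h
Reagents that add atoms: magnesium, [Mg]
Why: Grignard formation by insertion of magnesium into the primary C–Br bond, in which slow addition of dilute bromide over excess metal holds back Wurtz dimerisation and the aryl methyl ethers are spectators.

Step 4
Reactants: 5 5-(3,5-dimethoxyphenyl)pentylmagnesium bromide (two molecules); 6 2,5-dibromothiophene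
Product: 8 2,5-bis[5-(3,5-dimethoxyphenyl)pentyl]thiophene, via monocoupled bromothiophene 7 (not isolated)
Conditions: 6 (1.0 equiv), Ni(dppp)Cl2 (3 mol %), Et2O, 0 °C; 5 (2.4 equiv) added dropwise; then reflux, 16 h; 1 M HCl, 0 °C
Reagents that add atoms: none
Why: A small part of 5 reduces the divalent nickel precatalyst to zerovalent nickel, which inserts into one C–Br bond of 6; bromide-for-alkyl exchange with 5 and reductive elimination from the cis-alkyl(thienyl)nickel complex then make the C5–C6 bond and give 7, and a second turn of the same cycle at the other C–Br bond makes C9–C10 and gives 8. This is a twofold Kumada–Corriu coupling, and its closest known form is the Ni(dppp)Cl2-catalysed reaction of primary alkylmagnesium bromides with 2-bromo- and 2,5-dibromothiophenes. No ring is closed and no stereocentre is formed, the gain being two sp3–sp2 bonds. Reductive elimination has to outrun beta-hydride elimination of the primary alkyl group, which the chelating dppp secures by leaving no free cis site on nickel and by holding the two carbon ligands next to each other. Both bromides have to react, which is secured by their identical activated positions next to sulfur, by the tendency of the released zerovalent nickel to stay bound to the thiophene pi system and move on to the second C–Br bond, and by the modest excess of 5. Cross-coupling also has to beat bromine–magnesium exchange between 5 and 6, which would start thiophene–thiophene chain growth, and this is met by working in Et2O, charging 6 and catalyst first and adding 5 slowly at 0 °C; the aryl methyl ethers are not touched by this catalyst at ether reflux.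

Step 5
Reactants: 8 2,5-bis[5-(3,5-dimethoxyphenyl)pentyl]thiophene
Product: 9 1,14-bis(3,5-dimethoxyphenyl)tetradecane
Conditions: Raney Ni (W-2, about tenfold by weight), H2 (1 atm), EtOH–THF, reflux, 8 h; hot filtration through Celite
Reagents that add atoms: none
Why: Raney nickel reductive desulfurisation, the classical conversion of 2,5-dialkylthiophenes into unbranched alkanes, cleaves both C–S bonds and saturates the released four-carbon unit on the hydrogen-laden surface, while benzene rings and aryl methyl ethers survive at atmospheric pressure.

Step 6
Reactants: 9 1,14-bis(3,5-dimethoxyphenyl)tetradecane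
Product: 11 bisnorstriatol (1,14-bis(3,5-dihydroxyphenyl)tetradecane), via tetrakis(dibromoboryloxy) intermediate 10 (not isolated)
Conditions: BBr3 (6 equiv), CH2Cl2, −78 °C to rt, 12 h; then ice water, 0 °C; extraction with EtOAc
Reagents that add atoms: boron tribromide, BrB(Br)Br (boron and bromine are held by 10 only; none of them remains in 11)
Why: Lewis-acid aryl methyl ether cleavage, in which BBr3 binds each methoxy oxygen, bromide removes the methyl group in SN2 fashion to leave the aryloxydibromoborane 10, and water then hydrolyses the B–O bonds, the saturated chain offering nothing else to react.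

## Compound list

1 | 1-bromo-3,5-dimethoxybenzene | COc1cc(Br)cc(OC)c1 | starting material
2 | 3,5-dimethoxyphenylmagnesium bromide | COc1cc([Mg]Br)cc(OC)c1 | intermediate
3 | 1,5-dibromopentane | BrCCCCCBr | starting material
4 | 1-(5-bromopentyl)-3,5-dimethoxybenzene | COc1cc(CCCCCBr)cc(OC)c1 | intermediate
5 | 5-(3,5-dimethoxyphenyl)pentylmagnesium bromide | COc1cc(CCCCC[Mg]Br)cc(OC)c1 | intermediate
6 | 2,5-dibromothiophene | Brc1ccc(Br)s1 | starting material
7 | 2-bromo-5-[5-(3,5-dimethoxyphenyl)pentyl]thiophene | COc1cc(CCCCCc2ccc(Br)s2)cc(OC)c1 | intermediate
8 | 2,5-bis[5-(3,5-dimethoxyphenyl)pentyl]thiophene | COc1cc(CCCCCc2ccc(CCCCCc3cc(OC)cc(OC)c3)s2)cc(OC)c1 | intermediate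
9 | 1,14-bis(3,5-dimethoxyphenyl)tetradecane | COc1cc(OC)cc(CCCCCCCCCCCCCCc2cc(OC)cc(OC)c2)c1 | intermediate
10 | 1,14-bis[3,5-bis(dibromoboryloxy)phenyl]tetradecane | BrB(Br)Oc1cc(OB(Br)Br)cc(CCCCCCCCCCCCCCc2cc(OB(Br)Br)cc(OB(Br)Br)c2)c1 | intermediate
11 | bisnorstriatol | Oc1cc(O)cc(CCCCCCCCCCCCCCc2cc(O)cc(O)c2)c1 | target

## Step count and risks

Total steps: 6. Longest linear sequence: 6 (1 to 11); 3 and 6 enter as bought reagents.

**Step 4 is the riskiest.**
- Bromine–magnesium exchange between the alkyl Grignard reagent and the dibromide may compete with oxidative addition and feed nickel-catalysed thiophene–thiophene chain growth.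
- The second coupling may stall on the more electron-rich monoalkylated ring.
- Beta-hydride elimination and Grignard homocoupling may consume the arm. Hydrocarbon from these side paths has to be removed by chromatography at the thiophene stage, because after desulfurisation it would differ from the product only in chain length.
- The fallback sets out from 4 and comes back at 8. It reverses the polarity, so that no thienyl bromide is present. Commercial thiophene (c1ccsc1) is deprotonated with n-BuLi (THF, −78 to 0 °C) to 2-thienyllithium F1. Alkylation with bromide 4 (0 °C to reflux) gives 2-[5-(3,5-dimethoxyphenyl)pentyl]thiophene F2. A second deprotonation with n-BuLi (1.05 equiv, THF, −78 to 0 °C) takes place at the free alpha position, which is more acidic than the C–H between the two methoxy groups. This gives {5-[5-(3,5-dimethoxyphenyl)pentyl]thiophen-2-yl}lithium F3, and a second portion of 4 converts it into 8.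

**Step 2 comes second.**
- Substitution may continue at the second bromide.
- The aryl Grignard reagent may dimerise oxidatively on copper.
- Aryl transfer from copper may be sluggish, and removal of the surplus dibromide may be incomplete.
- The fallback sets out from 1 and comes back at 4. It builds the arm from a monofunctional five-carbon unit. Sonogashira coupling of 1 with pent-4-yn-1-ol (C#CCCCO; Pd(PPh3)2Cl2, CuI, Et3N, 70 °C) gives 5-(3,5-dimethoxyphenyl)pent-4-yn-1-ol F4. Hydrogenation (H2, Pd/C, EtOAc) gives 5-(3,5-dimethoxyphenyl)pentan-1-ol F5. An Appel reaction (CBr4, PPh3, CH2Cl2, 0 °C) then gives 4.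

**Step 5 comes third.**
- C–S hydrogenolysis may stay incomplete.
- Partly saturated or olefinic material may persist when the nickel batch is poor in hydrogen.
- The lipophilic product may be held back on the large mass of metal.
- The fallback sets out from 5 and comes back at 9. It brings in the four central carbons already saturated. It gives up the heteroaromatic linchpin and is kept only as a rescue. Grignard reagent 5 (2.3 equiv) is coupled with 1,4-dibromobutane (BrCCCCBr) under Li2CuCl4 catalysis (5 mol %, THF–Et2O, 0 °C to rt). The reaction passes through 1-(9-bromononyl)-3,5-dimethoxybenzene F6, which reacts on in the same flask to give 9.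

## Further compounds

F1 | step 4 | 2-thienyllithium | [Li]c1cccs1
F2 | step 4 | 2-[5-(3,5-dimethoxyphenyl)pentyl]thiophene | COc1cc(CCCCCc2cccs2)cc(OC)c1
F3 | step 4 | {5-[5-(3,5-dimethoxyphenyl)pentyl]thiophen-2-yl}lithium | COc1cc(CCCCCc2ccc([Li])s2)cc(OC)c1
F4 | step 2 | 5-(3,5-dimethoxyphenyl)pent-4-yn-1-ol | COc1cc(C#CCCCO)cc(OC)c1
F5 | step 2 | 5-(3,5-dimethoxyphenyl)pentan-1-ol | COc1cc(CCCCCO)cc(OC)c1
F6 | step 5 | 1-(9-bromononyl)-3,5-dimethoxybenzene | COc1cc(CCCCCCCCCBr)cc(OC)c1
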